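**Retrosynthetic overview**
1. Target 9 ← ketone 8 by hydroxyl-directed 1,3-anti reduction of the C6 carbonyl (sets C6); 8 ← 7 ← 6 by desilylation and benzoylation of the primary alcohol.
2. Key disconnection C1–CH2: hydroxymethyl enone 6 ← formaldehyde + enone 5 (Morita–Baylis–Hillman), with 5 made in the same flask from bromodiene 3 by singlet-oxygen [4+2] addition and O–O reduction.
3. Enabling feature: the bromine on diene terminus C6. In the 2,3-dioxabicyclo[2.2.2]oct-5-ene 4 it makes bridgehead C6 a masked ketone, so O–O cleavage gives the enone O=C6–C1=C2, whose only α-carbon is C1, the carbon that must carry CH2OBz; bromine leaves as bromide.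
4. 3 ← 1, the commercial cis-dihydrodiol of bromobenzene (an arene at a lower oxidation level): distal OH silylated, proximal OH benzoylated, which is already the C5 benzoate of the target.
5. Rings: the carbocycle is carried from 1 and never formed; the only ring formed is the temporary 1,2-dioxine of 4, closed and opened in step 3. Stereocenters: C4 and C5 from 1, C3 from anti addition of singlet oxygen, C6 from the directed reduction.

Key step: step 3

Assumption: under kinetic control the bulky silyl chloride is taken to react at the hydroxyl of 1 remote from bromine (the less hindered, more nucleophilic one); TDS = thexyldimethylsilyl = dimethyl(2,3-dimethylbutan-2-yl)silyl.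

Step 1
Reactants: 1 (1S,2S)-3-bromocyclohexa-3,5-diene-1,2-diol
Product: 2 (1S,6S)-2-bromo-6-[(thexyldimethylsilyl)oxy]cyclohexa-2,4-dien-1-ol
Conditions: TDSCl (1.05 equiv), imidazole, DMF, −10 °C
Reagents that add atoms: thexyldimethylsilyl chloride, CC(C)C(C)(C)[Si](C)(C)Cl
Why: Kinetic mono-silylation (silyl ether formation); the hydroxyl next to the C–Br carbon is more hindered and inductively deactivated, so the bulky thexyl reagent should cap the distal hydroxyl, and no stereocenter is touched.

Step 2
Reactants: 2 (1S,6S)-2-bromo-6-[(thexyldimethylsilyl)oxy]cyclohexa-2,4-dien-1-ol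
Product: 3 (1S,6S)-2-bromo-6-[(thexyldimethylsilyl)oxy]cyclohexa-2,4-dien-1-yl benzoate
Conditions: BzCl, pyridine, DMAP (cat.), CH2Cl2, 0 °C
Reagents that add atoms: benzoyl chloride, O=C(Cl)c1ccccc1
Why: DMAP-catalysed acylation of the remaining proximal allylic hydroxyl with an acid chloride; only the O–H bond reacts, so configuration is retained, and with both oxygens capped no free hydroxyl can steer singlet oxygen to the syn face in step 3.

Step 3
Reactants: 3 (1S,6S)-2-bromo-6-[(thexyldimethylsilyl)oxy]cyclohexa-2,4-dien-1-yl benzoate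
Product: 6 (1S,5R,6S)-5-hydroxy-3-(hydroxymethyl)-2-oxo-6-[(thexyldimethylsilyl)oxy]cyclohex-3-en-1-yl benzoate, via bromo endoperoxide 4 (not isolated), via hydroxy enone 5 (not isolated)
Conditions: O2, TPP (cat.), hν, CH2Cl2, −40 °C; then thiourea, NaHCO3, MeOH, −40 °C to rt; then 37% aq. CH2O, imidazole, THF, rt
Reagents that add atoms: dioxygen (as singlet oxygen), O=O; formaldehyde, C=O
Why: Sensitised singlet oxygen adds to the diene termini C3 and C6 of 3 in a suprafacial [4+2] cycloaddition, closing the 1,2-dioxine ring of the 2,3-dioxabicyclo[2.2.2]oct-5-ene 4 on the face opposite to the two cis oxygen substituents, so the C3 stereocenter (R) is set by steric substrate control. Thiourea then cleaves the O–O bond, the C6 bromohydrin collapses with loss of bromide to the C6 ketone, and enone 5 undergoes an imidazole-catalysed Morita–Baylis–Hillman reaction with formaldehyde (conjugate addition of imidazole to C2, aldol addition of the C1 enolate to CH2O, E1cB release of imidazole), which forms the C1–CH2 bond. The closest known reaction types are the photooxygenation–thiourea reduction of halodiene cis-diol derivatives to 4-hydroxy enones and the aqueous-formaldehyde Baylis–Hillman hydroxymethylation of cyclohex-2-enones; here they are simply run in one flask. The step needs facial selectivity in the cycloaddition (secured by the silyl ether and benzoate on one face and the absence of a free hydroxyl), regioselectivity of the carbonyl (secured by bromine, which makes C6 and not C3 the ketone) and of C–C bond formation (C1 is the only enone α-carbon), and survival of the α-benzoyloxy β-silyloxy ketone (secured by the nearly neutral bicarbonate–imidazole buffer at room temperature). The Baylis–Hillman stage creates no stereocenter and leaves C3, C4 and C5 untouched.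

Step 4
Reactants: 6 (1S,5R,6S)-5-hydroxy-3-(hydroxymethyl)-2-oxo-6-[(thexyldimethylsilyl)oxy]cyclohex-3-en-1-yl benzoate
Product: 7 [(3R,4S,5S)-5-(benzoyloxy)-3-hydroxy-6-oxo-4-[(thexyldimethylsilyl)oxy]cyclohex-1-en-1-yl]methyl benzoate
Conditions: BzCl (1.05 equiv), 2,4,6-collidine, CH2Cl2, −40 °C
Reagents that add atoms: benzoyl chloride, O=C(Cl)c1ccccc1
Why: Chemoselective O-acylation; with a hindered, non-nucleophilic base at low temperature the primary allylic alcohol should react far faster than the secondary C3 hydroxyl next to the silyl ether, and nucleophilic amines are avoided because the product is a Baylis–Hillman-type allylic ester open to SN2′ attack.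

Step 5
Reactants: 7 [(3R,4S,5S)-5-(benzoyloxy)-3-hydroxy-6-oxo-4-[(thexyldimethylsilyl)oxy]cyclohex-1-en-1-yl]methyl benzoate
Product: 8 [(3R,4S,5S)-5-(benzoyloxy)-3,4-dihydroxy-6-oxocyclohex-1-en-1-yl]methyl benzoate
Conditions: 48% aq. HF, MeCN, 0 °C
Reagents that add atoms: none
Why: Acidic fluoride cleavage of the silyl ether (desilylation); the amine-free acidic medium should suppress 1,2-benzoyl migration, retro-aldol opening and SN2′ loss of the allylic benzoate, and no stereocenter is affected.

Step 6
Reactants: 8 [(3R,4S,5S)-5-(benzoyloxy)-3,4-dihydroxy-6-oxocyclohex-1-en-1-yl]methyl benzoate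
Product: 9 [(3R,4S,5R,6S)-5-(benzoyloxy)-3,4,6-trihydroxycyclohex-1-en-1-yl]methyl benzoate
Conditions: Me4NBH(OAc)3, MeCN/AcOH (1:1), −30 °C
Reagents that add atoms: none
Why: Hydroxyl-directed Evans–Saksena reduction; the C4 hydroxyl exchanges onto boron and delivers hydride to the C6 carbonyl from its own face through a chair-like six-membered transition state, which should give the 1,3-anti diol with C6–OH trans to the C5 benzoate (6S), whereas undirected hydride would attack anti to the C5 benzoate and give the epimer.

**Compound list**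
1 | (1S,2S)-3-bromocyclohexa-3,5-diene-1,2-diol | BrC1=CC=C[C@H](O)[C@@H]1O | starting material
2 | (1S,6S)-2-bromo-6-[(thexyldimethylsilyl)oxy]cyclohexa-2,4-dien-1-ol | BrC1=CC=C[C@H](O[Si](C)(C)C(C)(C)C(C)C)[C@@H]1O | intermediate
3 | (1S,6S)-2-bromo-6-[(thexyldimethylsilyl)oxy]cyclohexa-2,4-dien-1-yl benzoate | BrC1=CC=C[C@H](O[Si](C)(C)C(C)(C)C(C)C)[C@@H]1OC(=O)c1ccccc1 | intermediate
4 | (1R,4R,7S,8R)-1-bromo-8-[(thexyldimethylsilyl)oxy]-2,3-dioxabicyclo[2.2.2]oct-5-en-7-yl benzoate (O–O bridge anti to both oxygen substituents) | Br[C@]12OO[C@H](C=C1)[C@H](O[Si](C)(C)C(C)(C)C(C)C)[C@@H]2OC(=O)c1ccccc1 | intermediate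
5 | (1S,5R,6S)-5-hydroxy-2-oxo-6-[(thexyldimethylsilyl)oxy]cyclohex-3-en-1-yl benzoate | O=C1C=C[C@@H](O)[C@H](O[Si](C)(C)C(C)(C)C(C)C)[C@@H]1OC(=O)c1ccccc1 | intermediate
6 | (1S,5R,6S)-5-hydroxy-3-(hydroxymethyl)-2-oxo-6-[(thexyldimethylsilyl)oxy]cyclohex-3-en-1-yl benzoate | O=C1C(CO)=C[C@@H](O)[C@H](O[Si](C)(C)C(C)(C)C(C)C)[C@@H]1OC(=O)c1ccccc1 | intermediate
7 | [(3R,4S,5S)-5-(benzoyloxy)-3-hydroxy-6-oxo-4-[(thexyldimethylsilyl)oxy]cyclohex-1-en-1-yl]methyl benzoate | O=C(OCC1=C[C@@H](O)[C@H](O[Si](C)(C)C(C)(C)C(C)C)[C@H](OC(=O)c2ccccc2)C1=O)c1ccccc1 | intermediate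
8 | [(3R,4S,5S)-5-(benzoyloxy)-3,4-dihydroxy-6-oxocyclohex-1-en-1-yl]methyl benzoate | O=C(OCC1=C[C@@H](O)[C@H](O)[C@H](OC(=O)c2ccccc2)C1=O)c1ccccc1 | intermediate
9 | [(3R,4S,5R,6S)-5-(benzoyloxy)-3,4,6-trihydroxycyclohex-1-en-1-yl]methyl benzoate | O=C(OCC1=C[C@@H](O)[C@H](O)[C@H](OC(=O)c2ccccc2)[C@H]1O)c1ccccc1 | target

**Total step count:** 6. **Longest linear sequence:** 6 steps (from 1).

**Steps most likely to fail**

Step 3 (key step). The α-benzoyloxy β-silyloxy ketone may not survive the aqueous amine stage: E1cB loss of silanol with aromatisation, or imidazole-mediated cleavage of the C5 benzoate. Thiourea residues may also consume formaldehyde. Fallback: setting out from 3, the sequence is stopped after the thiourea stage and hydroxy enone 5 is isolated. α-Iodination (I2, pyridine, CH2Cl2, 0 °C) should give (1S,5R,6S)-5-hydroxy-3-iodo-2-oxo-6-[(thexyldimethylsilyl)oxy]cyclohex-3-en-1-yl benzoate F1. A Stille coupling of F1 with (tributylstannyl)methanol (Pd2(dba)3, AsPh3, CuI, dioxane, 60 °C) then forms the same C1–CH2 bond under neutral, non-aqueous conditions and comes back to the route at 6.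

Step 6. Facial selectivity may be poor if external hydride attack anti to the C5 benzoate, or delivery from the C3 hydroxyl, competes with delivery from the C4 hydroxyl. Conjugate (SN2′) reduction with loss of the allylic benzoate is a further risk. Fallback: setting out from 8, a reagent-controlled Corey–Bakshi–Shibata reduction ((S)-Me-CBS, BH3·SMe2, THF, −20 °C) is used. The trisubstituted alkenyl arm C1 is taken as the large group, which should deliver hydride to the face syn to the C4 and C5 oxygens. This comes back to the route at 9 directly; no new compound is made (F0).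

Step 5. During desilylation the primary allylic benzoate of the Baylis–Hillman-type enone may be lost by SN2′ substitution or solvolysis, and the C5 benzoyl group may migrate to the freed C4 hydroxyl. Fallback: setting out from 6, the silyl ether is removed before the primary benzoate is installed (48% aq. HF, MeCN, 0 °C), which should give (1S,5R,6S)-5,6-dihydroxy-3-(hydroxymethyl)-2-oxocyclohex-3-en-1-yl benzoate F2. The primary hydroxyl of F2 is then benzoylated selectively (BzCl, 2,4,6-collidine, CH2Cl2, −40 °C), which comes back to the route at 8, so the allylic primary benzoate never meets fluoride.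

**Further compounds**
F1 | step 3 | (1S,5R,6S)-5-hydroxy-3-iodo-2-oxo-6-[(thexyldimethylsilyl)oxy]cyclohex-3-en-1-yl benzoate | O=C1C(I)=C[C@@H](O)[C@H](O[Si](C)(C)C(C)(C)C(C)C)[C@@H]1OC(=O)c1ccccc1
F0 | step 6 | none | none
F2 | step 5 | (1S,5R,6S)-5,6-dihydroxy-3-(hydroxymethyl)-2-oxocyclohex-3-en-1-yl benzoate | O=C1C(CO)=C[C@@H](O)[C@H](O)[C@@H]1OC(=O)c1ccccc1
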